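**Plan**

- Retrosynthetic cuts, in order: (a) O1–C2 and C3–C3a of the dihydrofuran (aryl bromide plus isoprene); (b) the C5–acyl bond; (c) the pyrone bonds C3'–C4' and O1'–C2' (primed = pyrone); (d) the C–C and C–O bonds of a chroman-2-one that is not part of the target.
- Enabling feature: the chain O–C7a–C7–CH2–C3'–C2' is six atoms long, so the pyrone carbonyl C2' and the oxygen on C7a can be held as the lactone of a dihydrocoumarin fused to the phloroglucinol ring, with C3' as its enolisable α-carbon.
- Forward: phloroglucinol and acrylic acid give the chromanone; its enolate and methylketene dimer build the pyrone ring while the lactone ring opens; MOM removal leaves a mirror-symmetric trihydroxybenzyl ring, so acylation can give only one ketone; bromination fills the last ring position; the dihydrofuran ring is closed last.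
- Stereochemistry: the side-chain centre is bought as (R)-2-methylbutanoic acid; C2 (R) is set by the chiral ligand on palladium in the isoprene annulation. O1 is selected because the phenol para to the acyl group is not chelated to the ketone and is the most acidic one.

Key step: step 4

Remark: unprimed locants refer to the dihydrobenzofuran and primed ones to the pyrone; the methylketene dimer is used as the racemate because its stereocentre disappears in the pyrone.

Step 1
Reactants: 1 phloroglucinol; 2 acrylic acid
Product: 3 5,7-dihydroxychroman-2-one
Conditions: Amberlyst-15, toluene, reflux, azeotropic removal of water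
Reagents that add atoms: none
Why: Acid-mediated hydroarylation (Friedel–Crafts conjugate alkylation) of the very electron-rich ring followed by lactonisation onto an ortho phenol should give the dihydrocoumarin; all ring carbons and oxygens of 1 are equivalent, so there is no regiochemical choice.

Step 2
Reactants: 3 5,7-dihydroxychroman-2-one
Product: 4 5,7-bis(methoxymethoxy)chroman-2-one
Conditions: MOMCl (2.4 equiv), i-Pr2NEt, CH2Cl2, 0 °C to rt
Reagents that add atoms: chloromethyl methyl ether, COCCl
Why: Standard O-alkylation of phenols to MOM acetals under a hindered amine base that does not open the aryl lactone; the ethers remove the acidic protons that would otherwise consume the enolate in step 4.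

Step 3
Reactants: 5 propanoyl chloride
Product: 7 racemic (Z)-4-ethylidene-3-methyloxetan-2-one (methylketene dimer), via methylketene 6 (not isolated)
Conditions: 5 (2 equiv per 7 formed), Et3N (1.05 equiv per acid chloride), Et2O, 0 °C to rt; filtration; distillation
Reagents that add atoms: propanoyl chloride (a second molecule of 5), CCC(=O)Cl
Why: Each of two molecules of 5 loses HCl to the amine to give methylketene 6, and two molecules of 6 combine in the known amine-mediated [2+2] ketene dimerisation to the β-lactone enol ether 7.

Step 4
Reactants: 4 5,7-bis(methoxymethoxy)chroman-2-one; 7 methylketene dimer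
Product: 10 6-ethyl-4-hydroxy-3-[2-hydroxy-4,6-bis(methoxymethoxy)benzyl]-5-methyl-2H-pyran-2-one, via chromanone lithium enolate 8 (not isolated), via 3-acylchromanone tricarbonyl intermediate 9 (not isolated)
Conditions: LiN(SiMe3)2 (1.05 equiv), THF, −78 °C; then 7 (1.1 equiv), −78 °C to rt, then 40 °C; cold 1 M HCl to pH 3
Reagents that add atoms: none
Why: Proposed new method: Enolate 8 should attack the acyl carbon of the strained β-lactone 7; ring opening forms the C3'–C4' bond and an ethyl-ketone enolate that is quenched internally by the now strongly acidic C3'–H, leaving the chelated monoanion of 9 with no net use of base. In that anion the oxygen of the distal ketone (future O1') adds to the aryl lactone carbonyl (future C2') in a 6-exo-trig addition–elimination, the aryloxide leaves as from an activated ester, and enolisation of the pyran-2,4-dione gives the 4-hydroxy-2-pyrone, whose acidity (it ends as the pyronate) makes the ring switch irreversible. The closest known reactions are ring-opening acyl transfer from ketene dimers to amines, alkoxides and lithium amides, Claisen C-acylation of lactone enolates, and base-induced lactonisation of 3,5-dioxo esters to 4-hydroxy-2-pyrones; combining them on an aryl lactone whose ester oxygen is the leaving group is the untested part. No stereocentre is formed and the one in 7 is destroyed. Only chemoselectivity is needed: complete enolisation at −78 °C before 7 is added suppresses Claisen self-condensation, loss of aryloxide from 8 gives only a tethered ketene that can re-close, the lithium counter-ion favours C- over O-acylation, and the MOM ethers keep the other two phenols silent.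

Step 5
Reactants: 10 6-ethyl-4-hydroxy-3-[2-hydroxy-4,6-bis(methoxymethoxy)benzyl]-5-methyl-2H-pyran-2-one
Product: 11 6-ethyl-4-hydroxy-5-methyl-3-(2,4,6-trihydroxybenzyl)-2H-pyran-2-one
Conditions: 3 M HCl, MeOH, 45 °C, argon
Reagents that add atoms: none
Why: Acid-catalysed acetal exchange removes both MOM groups while the pyrone and the diarylmethane tolerate dilute acid; the resulting ring has a mirror plane through the benzylic carbon, so its two open positions are equivalent.

Step 6
Reactants: 12 (R)-2-methylbutanoic acid
Product: 13 (R)-2-methylbutanoyl chloride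
Conditions: (COCl)2, DMF (cat.), CH2Cl2, 0 °C to rt; concentrated, used crude
Reagents that add atoms: oxalyl chloride, O=C(Cl)C(=O)Cl
Why: Acid chloride formation through the Vilsmeier-type chloroiminium species proceeds without base, so no ketene forms and the α-stereocentre should stay intact.

Step 7
Reactants: 11 6-ethyl-4-hydroxy-5-methyl-3-(2,4,6-trihydroxybenzyl)-2H-pyran-2-one; 13 (R)-2-methylbutanoyl chloride
Product: 14 6-ethyl-4-hydroxy-5-methyl-3-{2,4,6-trihydroxy-3-[(2R)-2-methylbutanoyl]benzyl}-2H-pyran-2-one
Conditions: AlCl3 (5 equiv), CH2Cl2/PhNO2, 0 °C to rt; cold 1 M HCl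
Reagents that add atoms: none
Why: Friedel–Crafts acylation of a free phloroglucinol ring; the two open positions are symmetry-equivalent and the first acyl group deactivates the ring, so one mono-ketone is expected, its stereocentre carried over unchanged from 13 (both pyrone carbons are blocked and any O-acyl pyrone is cleaved on work-up).

Step 8
Reactants: 14 6-ethyl-4-hydroxy-5-methyl-3-{2,4,6-trihydroxy-3-[(2R)-2-methylbutanoyl]benzyl}-2H-pyran-2-one
Product: 15 3-{3-bromo-2,4,6-trihydroxy-5-[(2R)-2-methylbutanoyl]benzyl}-6-ethyl-4-hydroxy-5-methyl-2H-pyran-2-one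
Conditions: NBS (1.0 equiv), THF, −20 to 0 °C, dark
Reagents that add atoms: N-bromosuccinimide, O=C1CCC(=O)N1Br
Why: Electrophilic aromatic bromination at the only unsubstituted ring carbon, which is flanked by two hydroxyl groups; one equivalent at low temperature should avoid ipso attack and dearomatisation.

Step 9
Reactants: 15 3-{3-bromo-2,4,6-trihydroxy-5-[(2R)-2-methylbutanoyl]benzyl}-6-ethyl-4-hydroxy-5-methyl-2H-pyran-2-one; 16 isoprene
Product: 17 6-ethyl-4-hydroxy-3-({(2R)-4,6-dihydroxy-5-[(2R)-2-methylbutanoyl]-2-(prop-1-en-2-yl)-2,3-dihydro-1-benzofuran-7-yl}methyl)-5-methyl-2H-pyran-2-one (target)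
Conditions: Pd2(dba)3 (2.5 mol%), chiral sulfinamide monophosphine ligand of the TY-Phos type (10 mol%, enantiomer giving 2R), K2CO3 (3 equiv), excess 16, 1,4-dioxane, 60 °C, sealed tube; NaH2PO4 buffer work-up
Reagents that add atoms: none
Why: Enantioselective Larock-type heteroannulation (Heck/Tsuji–Trost cascade) known for o-bromophenols and isoprene: oxidative addition to zerovalent palladium, insertion of the unsubstituted vinyl terminus and 5-exo capture of the π-allyl by the phenoxide para to the ketone (the most acidic phenol, not chelated to the ketone) should close the dihydrofuran, with the ligand controlling the face of C–O bond formation to set C2 as R.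

**Compound list**

1 | phloroglucinol | Oc1cc(O)cc(O)c1 | starting material
2 | acrylic acid | C=CC(=O)O | starting material
3 | 5,7-dihydroxychroman-2-one | O=C1CCc2c(O)cc(O)cc2O1 | intermediate
4 | 5,7-bis(methoxymethoxy)chroman-2-one | COCOc1cc(OCOC)c2CCC(=O)Oc2c1 | intermediate
5 | propanoyl chloride | CCC(=O)Cl | starting material
6 | methylketene | CC=C=O | intermediate
7 | racemic (Z)-4-ethylidene-3-methyloxetan-2-one (methylketene dimer) | C/C=C1\OC(=O)C1C | intermediate
8 | lithium enolate of 5,7-bis(methoxymethoxy)chroman-2-one | [Li+].COCOc1cc(OCOC)c2CC=C([O-])Oc2c1 | intermediate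
9 | 5,7-bis(methoxymethoxy)-3-(2-methyl-3-oxopentanoyl)chroman-2-one (mixture of tautomers and diastereomers, present as its lithium enolate) | CCC(=O)C(C)C(=O)C1Cc2c(OCOC)cc(OCOC)cc2OC1=O | intermediate
10 | 6-ethyl-4-hydroxy-3-[2-hydroxy-4,6-bis(methoxymethoxy)benzyl]-5-methyl-2H-pyran-2-one | CCc1oc(=O)c(Cc2c(O)cc(OCOC)cc2OCOC)c(O)c1C | intermediate
11 | 6-ethyl-4-hydroxy-5-methyl-3-(2,4,6-trihydroxybenzyl)-2H-pyran-2-one | CCc1oc(=O)c(Cc2c(O)cc(O)cc2O)c(O)c1C | intermediate
12 | (R)-2-methylbutanoic acid | CC[C@@H](C)C(=O)O | starting material
13 | (R)-2-methylbutanoyl chloride | CC[C@@H](C)C(=O)Cl | intermediate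
14 | 6-ethyl-4-hydroxy-5-methyl-3-{2,4,6-trihydroxy-3-[(2R)-2-methylbutanoyl]benzyl}-2H-pyran-2-one | CCc1oc(=O)c(Cc2c(O)cc(O)c(C(=O)[C@H](C)CC)c2O)c(O)c1C | intermediate
15 | 3-{3-bromo-2,4,6-trihydroxy-5-[(2R)-2-methylbutanoyl]benzyl}-6-ethyl-4-hydroxy-5-methyl-2H-pyran-2-one | CCc1oc(=O)c(Cc2c(O)c(Br)c(O)c(C(=O)[C@H](C)CC)c2O)c(O)c1C | intermediate
16 | isoprene | C=CC(C)=C | starting material
17 | 6-ethyl-4-hydroxy-3-({(2R)-4,6-dihydroxy-5-[(2R)-2-methylbutanoyl]-2-(prop-1-en-2-yl)-2,3-dihydro-1-benzofuran-7-yl}methyl)-5-methyl-2H-pyran-2-one | C=C(C)[C@H]1Cc2c(O)c(C(=O)[C@H](C)CC)c(O)c(Cc3c(O)c(C)c(CC)oc3=O)c2O1 | target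

**Totals**

Total step count: 9. Longest linear sequence: 7 steps (steps 1, 2, 4, 5, 7, 8, 9); steps 3 and 6 prepare the two side reagents.

**Steps most likely to fail**

1. Step 4 (ring switch). What may go wrong:
 - proton transfer from the acidic C3–H of the ketene dimer to the enolate instead of acyl transfer;
 - O-acylation of the enolate;
 - stalling at the open tricarbonyl stage because the lithium chelate does not attack the lactone carbonyl;
 - oligomerisation through intermolecular ketene capture.

 The fallback uses known chemistry, leaves from phloroglucinol 1 and returns at 10. Vilsmeier–Haack formylation of 1 (POCl3, DMF, then aqueous hydrolysis) would give 2,4,6-trihydroxybenzaldehyde F1. MOMCl and i-Pr2NEt would cap its two non-chelated phenols to give 2-hydroxy-4,6-bis(methoxymethoxy)benzaldehyde F2. Separately, commercial 3-(trimethylsilyloxy)pent-2-ene and malonyl dichloride (Et2O, −78 °C to rt) would give 6-ethyl-4-hydroxy-5-methyl-2H-pyran-2-one F3 by the silyl enol ether route to 4-hydroxy-2-pyrones. A proline-catalysed Knoevenagel condensation of F2 with F3 run in the presence of Hantzsch ester (three-component reductive benzylation) would then reduce the benzylidene intermediate in situ and give 10.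

2. Step 9 (heteroannulation). What may go wrong:
 - slow oxidative addition into the very electron-rich polyphenoxide and competing reductive debromination;
 - ring closure through the chelated oxygen ortho to the ketone instead of the para oxygen;
 - insufficient facial control by the ligand;
 - base-induced erosion at the α-keto stereocentre on heating.

 The fallback avoids oxidative addition, leaves from 14 and returns at 17. Commercial 2-methyl-2-vinyloxirane would be opened 1,4 with CuCl2/LiCl to (E)-4-chloro-2-methylbut-2-en-1-ol F4, which ClCO2Me and pyridine would convert into (E)-4-chloro-2-methylbut-2-en-1-yl methyl carbonate F5. C-Alkylation of the phloroglucinolate of 14 at its only free ring carbon with the allylic chloride end of F5 (aqueous K2CO3, NaI cat.) would give (E)-4-{3-[(6-ethyl-4-hydroxy-5-methyl-2-oxo-2H-pyran-3-yl)methyl]-2,4,6-trihydroxy-5-[(2R)-2-methylbutanoyl]phenyl}-2-methylbut-2-en-1-yl methyl carbonate F6. Its intramolecular asymmetric allylic etherification (Tsuji–Trost cyclisation; Pd2(dba)3 and a C2-symmetric trans-1,2-diaminocyclohexane bis(2-diphenylphosphinobenzamide) ligand, CH2Cl2, rt) is a known way to 2-isopropenyl-2,3-dihydrobenzofurans of high enantiomeric purity. At room temperature without added strong base only the para phenol should act as the nucleophile, which would give 17.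

3. Step 7 (Friedel–Crafts acylation). What may go wrong:
 - acid-induced cleavage or scrambling of the methylene bridge between the two electron-rich rings;
 - enolisation and epimerisation next to the new ketone under the Lewis acid;
 - persistent O-acylation.

 The fallback introduces the ketone before the bridge exists; it leaves from 1 and 13, returns at 14, and gives up the lactone tether for this part of the route. Friedel–Crafts acylation of phloroglucinol 1 with 13 (AlCl3, CH2Cl2/PhNO2) would give (2R)-2-methyl-1-(2,4,6-trihydroxyphenyl)butan-1-one F7. The pyrone 6-ethyl-4-hydroxy-5-methyl-2H-pyran-2-one F3, made as in the first fallback, would be aminomethylated with N,N-dimethylmethyleneiminium iodide to the Mannich base 3-[(dimethylamino)methyl]-6-ethyl-4-hydroxy-5-methyl-2H-pyran-2-one F8. Warming F8 with F7 should expel dimethylamine to a 3-methylene pyrandione that is trapped at a ring carbon of F7 (Mannich-type methylene coupling) and so gives 14.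

**Further compounds**

F1 | step 4 | 2,4,6-trihydroxybenzaldehyde | O=Cc1c(O)cc(O)cc1O
F2 | step 4 | 2-hydroxy-4,6-bis(methoxymethoxy)benzaldehyde | COCOc1cc(O)c(C=O)c(OCOC)c1
F3 | step 4 | 6-ethyl-4-hydroxy-5-methyl-2H-pyran-2-one | CCc1oc(=O)cc(O)c1C
F4 | step 9 | (E)-4-chloro-2-methylbut-2-en-1-ol | OC/C(C)=C/CCl
F5 | step 9 | (E)-4-chloro-2-methylbut-2-en-1-yl methyl carbonate | COC(=O)OC/C(C)=C/CCl
F6 | step 9 | (E)-4-{3-[(6-ethyl-4-hydroxy-5-methyl-2-oxo-2H-pyran-3-yl)methyl]-2,4,6-trihydroxy-5-[(2R)-2-methylbutanoyl]phenyl}-2-methylbut-2-en-1-yl methyl carbonate | CCc1oc(=O)c(Cc2c(O)c(C/C=C(\C)COC(=O)OC)c(O)c(C(=O)[C@H](C)CC)c2O)c(O)c1C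
F7 | step 7 | (2R)-2-methyl-1-(2,4,6-trihydroxyphenyl)butan-1-one | CC[C@@H](C)C(=O)c1c(O)cc(O)cc1O
F8 | step 7 | 3-[(dimethylamino)methyl]-6-ethyl-4-hydroxy-5-methyl-2H-pyran-2-one | CCc1oc(=O)c(CN(C)C)c(O)c1C
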